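With rings lettered A (methoxy), B (para-linked), C (hydroxy) and D (meta-linked), everything rests on cutting the bond between the C–D ether oxygen and its ring D carbon. Ring D carries nothing but this oxygen and a meta CH2, so no electron-withdrawing group can assist an SNAr there. The same carbon is, however, the ipso carbon of a 3-alkylbenzoic acid. The macrocycle is therefore closed first as a 21-membered aryl benzoate. In it the ring C oxygen para to the bridge is acylated by the ring D carboxyl, and the neighbouring ring C oxygen is a MOM ether. Palladium-mediated CO extrusion then forges O–C(ring D) and contracts the lactone to the 20-membered diether in one operation.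

Key step: step 12

Remark on the chemistry: the alkene geometry in 4, 6 and 13 does not matter because step 9 saturates both double bonds, so the A–D alkene is carried and drawn as an E/Z mixture.

Design of the precursor:
- The ring C oxygen next to the ester cannot be an acyl group, because a 1,2-acyl shift across the catechol oxygens would scramble the ring size.
- It cannot be a sulfonate, which would offer a second site for oxidative addition.
- It cannot be a benzyl ether, which would be lost in step 9.
- MOM meets all three demands. It should stand K3PO4 at 150 °C, it keeps the ring C aryloxide electron-rich, and it falls to catalytic acid.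
- In starting material 7 the benzyl group already marks O-4, so step 9 frees only the oxygen that is to be acylated.

Ring count: the shortest path round 17 and 18 is 3 (A) + O + 4 (B) + 2 + 4 (C) + O + 3 (D) + 2 = 20 atoms. The ester carbon makes it 21 in 16.

Step 1
Reactants: 1 methyl 3-(bromomethyl)benzoate
Product: 2 [3-(methoxycarbonyl)benzyl]triphenylphosphonium bromide
Conditions: PPh3, toluene, 110 °C
Reagents that add atoms: triphenylphosphine, c1ccc(cc1)P(c1ccccc1)c1ccccc1
Why: SN2 quaternisation of a primary benzylic bromide by PPh3 (phosphonium salt formation) should be clean, since the salt crystallises from toluene and the ester is not touched.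

Step 2
Reactants: 2 [3-(methoxycarbonyl)benzyl]triphenylphosphonium bromide; 3 isovanillin (3-hydroxy-4-methoxybenzaldehyde)
Product: 4 methyl 3-[2-(3-hydroxy-4-methoxyphenyl)ethenyl]benzoate (E/Z mixture)
Conditions: NaOMe (2.2 equiv), MeOH, 0 °C to rt
Reagents that add atoms: none
Why: Wittig olefination under methoxide, which is degenerate towards the methyl ester; the extra base turns 3 into a phenoxide that lies meta to the formyl group and cannot damp its electrophilicity by conjugation, so no phenol protection should be needed.

Step 3
Reactants: 4 methyl 3-[2-(3-hydroxy-4-methoxyphenyl)ethenyl]benzoate; 5 4-fluorobenzaldehyde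
Product: 6 methyl 3-{2-[3-(4-formylphenoxy)-4-methoxyphenyl]ethenyl}benzoate (E/Z mixture)
Conditions: K2CO3 (dry), DMF, 130 °C
Reagents that add atoms: none
Why: SNAr (addition–elimination) of the potassium phenoxide on a fluoroarene activated by its para formyl group is the standard entry to such A–O–B ethers, and the ester and alkene are inert to dry carbonate.

Step 4
Reactants: 7 4-benzyloxy-3-hydroxybenzaldehyde
Product: 8 4-(benzyloxy)-3-(methoxymethoxy)benzaldehyde
Conditions: MOMCl, iPr2NEt, CH2Cl2, 0 °C to rt
Reagents that add atoms: chloromethyl methyl ether, COCCl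
Why: O-alkylation of the only free phenol with a highly reactive alpha-chloro ether (MOM protection) should go cleanly under amine base and leave the aldehyde and the benzyl ether alone.

Step 5
Reactants: 8 4-(benzyloxy)-3-(methoxymethoxy)benzaldehyde
Product: 9 [4-(benzyloxy)-3-(methoxymethoxy)phenyl]methanol
Conditions: NaBH4, MeOH–THF, 0 °C
Reagents that add atoms: none
Why: Borohydride reduction of an aromatic aldehyde is chemoselective and basic, so both ether protecting groups should survive.

Step 6
Reactants: 9 [4-(benzyloxy)-3-(methoxymethoxy)phenyl]methanol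
Product: 11 4-(benzyloxy)-3-(methoxymethoxy)benzyl chloride, via benzylic mesylate 10 (not isolated)
Conditions: MsCl, Et3N, CH2Cl2, 0 °C; then LiCl, DMF, rt
Reagents that add atoms: methanesulfonyl chloride, CS(=O)(=O)Cl (its atoms stay only in 10); lithium chloride, [Li+].[Cl-]
Why: Mesylation followed by SN2 displacement with chloride keeps the medium basic throughout, so the acid-labile MOM acetal should survive where HX- or PBr3-based halogenations would endanger it.

Step 7
Reactants: 11 4-(benzyloxy)-3-(methoxymethoxy)benzyl chloride
Product: 12 diethyl [4-(benzyloxy)-3-(methoxymethoxy)benzyl]phosphonate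
Conditions: P(OEt)3 (neat), n-Bu4NI (cat.), 120 °C
Reagents that add atoms: triethyl phosphite, CCOP(OCC)OCC
Why: The Michaelis–Arbuzov reaction of an electron-rich benzylic halide runs under neutral conditions that MOM-protected benzyl halides are known to tolerate.

Step 8
Reactants: 12 diethyl [4-(benzyloxy)-3-(methoxymethoxy)benzyl]phosphonate; 6 methyl 3-{2-[3-(4-formylphenoxy)-4-methoxyphenyl]ethenyl}benzoate
Product: 13 methyl 3-{2-[3-(4-{(E)-2-[4-(benzyloxy)-3-(methoxymethoxy)phenyl]ethenyl}phenoxy)-4-methoxyphenyl]ethenyl}benzoate
Conditions: NaH, 15-crown-5 (cat.), THF, 0 °C to rt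
Reagents that add atoms: none
Why: In this Horner–Wadsworth–Emmons olefination the non-enolisable aldehyde of 6 is far more electrophilic than its methyl ester, the new alkene should be E, and the phosphate by-product washes out with water.

Step 9
Reactants: 13 the bis-stilbene benzyl ether
Product: 14 methyl 3-{2-[3-(4-{2-[4-hydroxy-3-(methoxymethoxy)phenyl]ethyl}phenoxy)-4-methoxyphenyl]ethyl}benzoate
Conditions: H2 (1 atm), Pd/C (10 wt% Pd), EtOAc–EtOH, rt
Reagents that add atoms: none
Why: Heterogeneous catalytic hydrogenation should saturate both stilbene double bonds and hydrogenolyse the aryl benzyl ether in one operation, while the MOM acetal, the methyl ester and the diaryl ether are inert.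

Step 10
Reactants: 14 the seco phenol methyl ester
Product: 15 3-{2-[3-(4-{2-[4-hydroxy-3-(methoxymethoxy)phenyl]ethyl}phenoxy)-4-methoxyphenyl]ethyl}benzoic acid
Conditions: LiOH·H2O, THF–MeOH–H2O, 40 °C; then 1 M HCl to pH 4, 0 °C
Reagents that add atoms: lithium hydroxide, [Li+].[OH-]
Why: Saponification of an unhindered methyl benzoate is routine, the MOM ether is stable to base, and a brief cold acidification to pH 4 should not cleave it.

Step 11
Reactants: 15 the seco hydroxy acid
Product: 16 21-membered aryl benzoate macrolactone (ring C O-4 acylated by the ring D carboxyl, ring C O-3 as MOM ether)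
Conditions: MNBA (2-methyl-6-nitrobenzoic anhydride), DMAP, CH2Cl2 (final about 1 mM), syringe-pump addition of 15 in THF, rt to 40 °C
Reagents that add atoms: none
Why: In this Shiina macrolactonisation MNBA and DMAP activate the unhindered ring D carboxyl group for acyl transfer to the ring C phenol, and slow addition keeps the seco acid so dilute that closure of the flexible 21-membered ring should outrun intermolecular acylation.

Step 12
Reactants: 16 21-membered aryl benzoate macrolactone
Product: 17 O-methoxymethyl pakyonol (20-membered diether)
Conditions: Pd(OAc)2 (0.2 equiv), 3,4-bis(dicyclohexylphosphino)thiophene (dcypt, 0.4 equiv), K3PO4 (1.5 equiv), toluene (5 mM), 150 °C, pressure vessel with large Ar headspace, vented to release CO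
Reagents that add atoms: none
Why: Proposed new method: zerovalent palladium, formed in situ from Pd(OAc)2 and the electron-rich chelating bisphosphine, should add oxidatively to the C(acyl)–O bond of 16, the ring D aryl should shift from the carbonyl carbon to the metal with loss of CO, and the cis-held aryl and aryloxide ligands should then join by C–O reductive elimination. The closest known reaction type is the palladium- or nickel-catalysed decarbonylative etherification of aryl (hetero)arenecarboxylates, which is established for open-chain and mostly azine-derived esters but not for a plain benzoate or a macrolactone. The 20-membered ring arises by ring contraction: both ends stay bound to one metal centre inside the macrocycle, so closure is an intramolecular reductive elimination and not a fresh end-to-end encounter. No stereocentre is formed. The selectivity needed is insertion at the ester C–O bond only; this bond is much weaker than the diaryl ether, methoxy and MOM-oxy aryl C–O bonds, which palladium (unlike nickel) leaves alone, and 16 offers no second acyl, sulfonyl or halide site. The ortho MOM-oxy and para alkyl groups keep the ring C aryloxide electron-rich, which should help the C–O bond-forming event, and venting CO guards against re-insertion and catalyst poisoning.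

Step 13
Reactants: 17 O-methoxymethyl pakyonol
Product: 18 pakyonol
Conditions: p-TsOH·H2O (0.2 equiv), MeOH–CH2Cl2, 40 °C
Reagents that add atoms: none
Why: Acid-catalysed acetal exchange with methanol (MOM cleavage) should remove only the acetal, since the aryl methyl ether and both diaryl ethers are inert to catalytic sulfonic acid.

Compound list
1 | methyl 3-(bromomethyl)benzoate | COC(=O)c1cccc(CBr)c1 | starting material
2 | [3-(methoxycarbonyl)benzyl]triphenylphosphonium bromide | COC(=O)c1cccc(C[P+](c2ccccc2)(c2ccccc2)c2ccccc2)c1.[Br-] | intermediate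
3 | isovanillin | COc1ccc(C=O)cc1O | starting material
4 | methyl 3-[2-(3-hydroxy-4-methoxyphenyl)ethenyl]benzoate (E/Z mixture) | COC(=O)c1cccc(C=Cc2ccc(OC)c(O)c2)c1 | intermediate
5 | 4-fluorobenzaldehyde | O=Cc1ccc(F)cc1 | starting material
6 | methyl 3-{2-[3-(4-formylphenoxy)-4-methoxyphenyl]ethenyl}benzoate (E/Z mixture) | COC(=O)c1cccc(C=Cc2ccc(OC)c(Oc3ccc(C=O)cc3)c2)c1 | intermediate
7 | 4-benzyloxy-3-hydroxybenzaldehyde | O=Cc1ccc(OCc2ccccc2)c(O)c1 | starting material
8 | 4-(benzyloxy)-3-(methoxymethoxy)benzaldehyde | COCOc1cc(C=O)ccc1OCc1ccccc1 | intermediate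
9 | [4-(benzyloxy)-3-(methoxymethoxy)phenyl]methanol | COCOc1cc(CO)ccc1OCc1ccccc1 | intermediate
10 | 4-(benzyloxy)-3-(methoxymethoxy)benzyl methanesulfonate | COCOc1cc(COS(C)(=O)=O)ccc1OCc1ccccc1 | intermediate
11 | 4-(benzyloxy)-3-(methoxymethoxy)benzyl chloride | COCOc1cc(CCl)ccc1OCc1ccccc1 | intermediate
12 | diethyl [4-(benzyloxy)-3-(methoxymethoxy)benzyl]phosphonate | CCOP(=O)(Cc1ccc(OCc2ccccc2)c(OCOC)c1)OCC | intermediate
13 | methyl 3-{2-[3-(4-{(E)-2-[4-(benzyloxy)-3-(methoxymethoxy)phenyl]ethenyl}phenoxy)-4-methoxyphenyl]ethenyl}benzoate (A–D alkene E/Z) | COC(=O)c1cccc(C=Cc2ccc(OC)c(Oc3ccc(/C=C/c4ccc(OCc5ccccc5)c(OCOC)c4)cc3)c2)c1 | intermediate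
14 | methyl 3-{2-[3-(4-{2-[4-hydroxy-3-(methoxymethoxy)phenyl]ethyl}phenoxy)-4-methoxyphenyl]ethyl}benzoate | COC(=O)c1cccc(CCc2ccc(OC)c(Oc3ccc(CCc4ccc(O)c(OCOC)c4)cc3)c2)c1 | intermediate
15 | 3-{2-[3-(4-{2-[4-hydroxy-3-(methoxymethoxy)phenyl]ethyl}phenoxy)-4-methoxyphenyl]ethyl}benzoic acid | OC(=O)c1cccc(CCc2ccc(OC)c(Oc3ccc(CCc4ccc(O)c(OCOC)c4)cc3)c2)c1 | intermediate
16 | 21-membered aryl benzoate macrolactone, ring C O-3 as MOM ether | COc1ccc2cc1Oc1ccc(cc1)CCc1ccc(c(OCOC)c1)OC(=O)c1cccc(c1)CC2 | intermediate
17 | O-methoxymethyl pakyonol | COc1ccc2cc1Oc1ccc(cc1)CCc1ccc(c(OCOC)c1)Oc1cccc(c1)CC2 | intermediate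
18 | pakyonol | COc1ccc2cc1Oc1ccc(cc1)CCc1ccc(c(O)c1)Oc1cccc(c1)CC2 | target

Total step count: 13. Longest linear sequence: 10 steps (7 to 18, steps 4 to 13). The other branch (1 to 18) counts 9.

Steps most likely to fail

1. Step 12.
- What may go wrong: oxidative addition to the ester of an electron-rich phenol may be slow. C–O reductive elimination from an electron-neutral, non-chelating aryl may also lag behind protodemetalation, CO re-insertion and aryloxide exchange between metal centres, which would open the ring or lead to oligomers.
- Fallback, from 16 back to 17, by known reaction types that make the same O–C(ring D) bond in two stages. A nickel-catalysed decarbonylative borylation is established for simple aryl benzoates (Ni(cod)2 with a trialkylphosphine or N-heterocyclic carbene ligand, B2pin2, carbonate base, dioxane, about 160 °C). After aqueous work-up it would open the lactone to the ring-opened phenol pinacol boronate F1. An intramolecular Chan–Lam–Evans coupling (Cu(OAc)2, pyridine, 4 Å sieves, air, CH2Cl2, about 1 mM) would then close the 20-membered ether and return to 17.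

2. Step 11.
- What may go wrong: intermolecular acylation (dimer and oligomer formation) and capping of the phenol by the activating anhydride may compete with ring closure.
- Fallback, from 4 and 12 back to 16: the ester bond is made intermolecularly and the ring is closed at the B–C bridge.
  - Hydrogenation of 4 (H2, Pd/C) would give methyl 3-[2-(3-hydroxy-4-methoxyphenyl)ethyl]benzoate F2.
  - SNAr with 5 as in step 3 would give the saturated aldehyde ester F3, and LiOH would give the aldehyde acid F4.
  - Hydrogenolysis of 12 (H2, Pd/C, EtOAc) would free the phenol phosphonate F5.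
  - Steglich-type esterification of F4 with F5 (EDC·HCl, DMAP, CH2Cl2) would give the open-chain aryl benzoate F6.
  - An intramolecular Horner–Wadsworth–Emmons reaction under slow addition (KHMDS, 18-crown-6, THF, −78 to 0 °C) would give the 21-membered stilbene lactone F7.
  - Hydrogenation (H2, Pd/C) would return to 16.

3. Step 2.
- What may go wrong: precipitation of the phenoxide of 3 and base-induced decomposition of the phosphonium salt may outpace the olefination.
- Fallback, from 2 back to 4: the A–D alkene is made by a Heck reaction, which tolerates a free phenol. Wittig methylenation of 2 with aqueous formaldehyde (K2CO3, rt) would give methyl 3-vinylbenzoate F8. Heck coupling of F8 with purchased 5-bromo-2-methoxyphenol (Pd(OAc)2, P(o-tol)3, Et3N, DMF, 100 °C) would deliver 4 as its E isomer.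

Further compounds
F1 | step 12 | 2-(methoxymethoxy)-4-{2-[4-(2-methoxy-5-{2-[3-(4,4,5,5-tetramethyl-1,3,2-dioxaborolan-2-yl)phenyl]ethyl}phenoxy)phenyl]ethyl}phenol | COc1ccc(CCc2cccc(B3OC(C)(C)C(C)(C)O3)c2)cc1Oc1ccc(CCc2ccc(O)c(OCOC)c2)cc1
F2 | step 11 | methyl 3-[2-(3-hydroxy-4-methoxyphenyl)ethyl]benzoate | COC(=O)c1cccc(CCc2ccc(OC)c(O)c2)c1
F3 | step 11 | methyl 3-{2-[3-(4-formylphenoxy)-4-methoxyphenyl]ethyl}benzoate | COC(=O)c1cccc(CCc2ccc(OC)c(Oc3ccc(C=O)cc3)c2)c1
F4 | step 11 | 3-{2-[3-(4-formylphenoxy)-4-methoxyphenyl]ethyl}benzoic acid | OC(=O)c1cccc(CCc2ccc(OC)c(Oc3ccc(C=O)cc3)c2)c1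
F5 | step 11 | diethyl [4-hydroxy-3-(methoxymethoxy)benzyl]phosphonate | CCOP(=O)(Cc1ccc(O)c(OCOC)c1)OCC
F6 | step 11 | 4-[(diethoxyphosphoryl)methyl]-2-(methoxymethoxy)phenyl 3-{2-[3-(4-formylphenoxy)-4-methoxyphenyl]ethyl}benzoate | CCOP(=O)(Cc1ccc(OC(=O)c2cccc(CCc3ccc(OC)c(Oc4ccc(C=O)cc4)c3)c2)c(OCOC)c1)OCC
F7 | step 11 | 21-membered lactone with a B–C stilbene bridge (either alkene geometry serves) | COc1ccc2cc1Oc1ccc(cc1)C=Cc1ccc(c(OCOC)c1)OC(=O)c1cccc(c1)CC2
F8 | step 2 | methyl 3-vinylbenzoate | COC(=O)c1cccc(C=C)c1
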